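A direct plan would take ring B from 2,4,6-trihydroxytoluene A1 (C-acylation, one O-methylation), would fasten a three-carbon chain to its last free ring carbon by way of the benzylic bromide A2, and would then build ring A on that chain by a Lewis-acid-mediated annulation of the tris(silyl enol ether) A3 with the alkoxy ynone A4; BCl3 would free the target from the resulting tri-ether A5.
Its weakest step would be the annulation of A3 with A4: a ring closure without precedent (a diene substituted at every carbon, a β-alkoxy ynone, a third silyl enol ether in the same molecule) that would leave the regiochemistry and the aromatisation of ring A to chance on the most advanced material of the plan.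
The second would be the run of formylation, O-benzylation, reduction, bromination and dianion alkylation that passes through A2: five steps that would add a tether and two protecting groups but no complexity, and whose crowded bromide would have to be displaced faster than the ring B ketone is enolised.
The third would be the closing BCl3 cleavage of one isopropyl and two benzyl ethers, which would have to spare the aryl methyl ether and an acid-sensitive bis(acylphloroglucinol)methane on the last intermediate.

**Plan of the new route**

Atom labels: ring A (three OH) C1 propanoyl, C2 OH, C3 CH2 bridge, C4 OH, C5 methyl, C6 OH; ring B (one OMe) C1' CH2 bridge, C2' OH, C3' propanoyl, C4' OH, C5' methyl, C6' OMe.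
Cuts: C1–C2 of ring A and C3'–C2' of ring B (in each ring the bond from the acyl-bearing carbon to the C–OH carbon beside the bridge) turn both arenes into 2H-pyran-2-ones, the lactones of two 4-methyl-3,5,7-trioxononanoic acids joined at their C2 atoms; the two CH2–C bonds then fall to formaldehyde and two copies of one lactone, and the ring-to-carbonyl bond of each propanoyl group (C1–CO, C3'–CO) to a Weinreb amide acylation of the C6 methyl of that lactone.
Enabling feature: each ring is a Claisen-folded nine-carbon tetraketide (oxygen on every second ring carbon, the acyl carbon between two C–OH), and the bridge sits on C3 of ring A and C1' of ring B, which are C2 of the chains and C3 of the 4-hydroxy-2-pyranones, their most nucleophilic carbon; the bridge on that carbon also shuts the rival aldol fold, which could not aromatise.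
Ring order: no benzene ring is present before the last step, in which ring B and ring A arise in one operation from the bis-lactone 10; the only event that tells the two halves apart is one O-methylation of the symmetric bis-lactone 8.
The weak steps do not arise: no cycloaddition onto a crowded diene, no tether and no protecting group (the bridge is formaldehyde, joined at the lactone stage), and no ether cleavage at the end (the last step is a base-mediated isomerisation).

Key step: step 5

Remark: hydroxy-pyranones, 1,3-diketones and the phloroglucinol rings are written in one tautomeric form each; the target has no stereocentre, and C4 of 3 and of 11 is a racemic, enolisable centre that disappears.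

Step 1
Reactants: 1 methyl 3-oxopentanoate
Product: 4 4-hydroxy-5,6-dimethyl-2H-pyran-2-one, via dianion 2 (not isolated), via dioxo ester 3 (not isolated)
Conditions: NaH, THF, 0 °C; n-BuLi, 0 °C; MeC(O)N(OMe)Me, −78 → 0 °C; 1 M HCl; then DBU, PhMe, 110 °C; 1 M HCl
Reagents that add atoms: N-methoxy-N-methylacetamide (CC(=O)N(C)OC)
Why: Weiler dianion acylation followed by lactonisation of a 3,5-dioxo ester: the γ-carbanion of 2 is its most nucleophilic site and is acylated only once because the chelated tetrahedral adduct of the Weinreb amide lasts until the quench, and under DBU the C5 enol oxygen of 3 closes onto the ester with loss of methanol to give the 4-hydroxy-2-pyranone.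

Step 2
Reactants: 4 4-hydroxy-5,6-dimethyl-2H-pyran-2-one
Product: 6 4-hydroxy-5-methyl-6-(2-oxobutyl)-2H-pyran-2-one, via dilithium dianion 5 (not isolated)
Conditions: LiN(i-Pr)2 (2.3 equiv), THF/DMPU, −78 → −20 °C; EtC(O)N(OMe)Me, −78 → 0 °C; 1 M HCl
Reagents that add atoms: N-methoxy-N-methylpropanamide (CCC(=O)N(C)OC)
Why: Lateral acylation of a 4-hydroxy-6-methyl-2-pyranone dianion, as known for triacetic acid lactone: after the hydroxyl, the second equivalent of amide base removes a proton from the C6 methyl, whose carbanion is a vinylogous enolate of the C4 carbonyl whereas that of the C5 methyl is not, and this carbanion is acylated by the Weinreb amide (Weinreb ketone synthesis), the adduct protecting the new ketone from the remaining base.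

Step 3
Reactants: 6 4-hydroxy-5-methyl-6-(2-oxobutyl)-2H-pyran-2-one (two molecules)
Product: 8 3,3'-methylenebis[4-hydroxy-5-methyl-6-(2-oxobutyl)-2H-pyran-2-one], via methylidene dione 7 (not isolated)
Conditions: aq HCHO (0.5 equiv), EtOH, 25 → 60 °C
Reagents that add atoms: formaldehyde (C=O)
Why: Knoevenagel condensation of formaldehyde at C3 of 6, the carbon between the lactone carbonyl and the enolic C4, followed by Michael addition of a second molecule of 6 through the same carbon to the methylidene dione 7, the way 3,3'-methylenebis(4-hydroxycoumarin) forms from 4-hydroxycoumarin; the less acidic methylene of the 2-oxobutyl arm should not compete.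

Step 4
Reactants: 8 3,3'-methylenebis[4-hydroxy-5-methyl-6-(2-oxobutyl)-2H-pyran-2-one]
Product: 10 4-hydroxy-3-{[4-methoxy-5-methyl-2-oxo-6-(2-oxobutyl)-2H-pyran-3-yl]methyl}-5-methyl-6-(2-oxobutyl)-2H-pyran-2-one, via monopotassium salt 9 (not isolated)
Conditions: K2CO3 (0.5 equiv), Me2SO4 (1.0 equiv), acetone, 25 → 40 °C; 0.5 M HCl
Reagents that add atoms: dimethyl sulfate (COS(=O)(=O)OC)
Why: O-Methylation of a 4-hydroxy-2H-pyran-2-one at the C4 oxygen with dimethyl sulfate and carbonate (the standard route to 4-methoxy-2-pyranones): half an equivalent of K2CO3 should remove one proton only, because the monoanion 9 is held by a hydrogen bond from the remaining hydroxyl, as in 3,3'-methylenebis(4-hydroxycoumarin), and is a weaker base than the anion of the product, so that 9 and not the anion of 10 should be the species alkylated until 8 is used up.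

Step 5
Reactants: 10 4-hydroxy-3-{[4-methoxy-5-methyl-2-oxo-6-(2-oxobutyl)-2H-pyran-3-yl]methyl}-5-methyl-6-(2-oxobutyl)-2H-pyran-2-one
Product: 13 1-[3-{[2,4-dihydroxy-6-methoxy-5-methyl-3-propanoylphenyl]methyl}-2,4,6-trihydroxy-5-methylphenyl]propan-1-one, via ring-opened ester 11 (not isolated), via arene lactone 12 (not isolated)
Conditions: Mg(OMe)2 (10 equiv), MeOH, 65 °C, Ar; then 1 M HCl, 0 °C
Reagents that add atoms: none
Why: Methoxide from Mg(OMe)2 should open each lactone at its carbonyl carbon to the methyl ester of a 3,5,7-trioxo acid (11 for the methoxy half), in which the C2=C3 bond inherited from the ring holds the ester carbon and C4 cis; the magnesium-chelated 1,3-diketone carbon C6 of the 2-oxobutyl arm then attacks the ester carbonyl (Claisen condensation), methoxide leaves and enolisation gives the benzene ring, first ring B (12) and then, through the less electrophilic anionic hydroxy-lactone, ring A. The closest known reaction type is the Mg(OMe)2-induced conversion of 6-(2-oxopropyl)-4-hydroxy-2H-pyran-2-one and of its 4-methyl ether into 2,4,6-trihydroxyacetophenone and 2,6-dihydroxy-4-methoxyacetophenone. Each ring closes by a 6-exo-trig C-acylation that forms the bond between the propanoyl-bearing carbon and the C–OH carbon beside the bridge (C3'–C2' in ring B, C1–C2 in ring A). No stereocentre is formed, and the sp3 carbon C4 of each opened chain is erased on aromatisation. The step needs the Claisen fold to win over the aldol fold, which is secured by the bridge on C2 of each chain (an aldol adduct of C2 with the C7 ketone would be quaternary at C2, could not aromatise and should revert) and by magnesium chelation, which steers such chains to C-acylation. It also needs the methyl ether to stay on the para oxygen of ring B, which is secured because C3 of that chain stays an enol ether carbon throughout and becomes C6'.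

**Compound list**

1 | methyl 3-oxopentanoate | CCC(=O)CC(=O)OC | starting material
2 | sodium lithium dianion of 1 | CC=C([O-])C=C([O-])OC.[Na+].[Li+] | intermediate (not isolated)
3 | methyl 4-methyl-3,5-dioxohexanoate (racemic) | CC(=O)C(C)C(=O)CC(=O)OC | intermediate (not isolated)
4 | 4-hydroxy-5,6-dimethyl-2H-pyran-2-one | CC1=C(C)C(O)=CC(=O)O1 | intermediate
5 | dilithium dianion of 4 | C=C1OC([O-])=CC([O-])=C1C.[Li+].[Li+] | intermediate (not isolated)
6 | 4-hydroxy-5-methyl-6-(2-oxobutyl)-2H-pyran-2-one | CCC(=O)CC1=C(C)C(O)=CC(=O)O1 | intermediate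
7 | 5-methyl-3-methylidene-6-(2-oxobutyl)-2H-pyran-2,4(3H)-dione | CCC(=O)CC1=C(C)C(=O)C(=C)C(=O)O1 | intermediate (not isolated)
8 | 3,3'-methylenebis[4-hydroxy-5-methyl-6-(2-oxobutyl)-2H-pyran-2-one] | CCC(=O)CC1=C(C)C(O)=C(CC2=C(O)C(C)=C(CC(=O)CC)OC2=O)C(=O)O1 | intermediate
9 | monopotassium salt of 8 | CCC(=O)CC1=C(C)C([O-])=C(CC2=C(O)C(C)=C(CC(=O)CC)OC2=O)C(=O)O1.[K+] | intermediate (not isolated)
10 | 4-hydroxy-3-{[4-methoxy-5-methyl-2-oxo-6-(2-oxobutyl)-2H-pyran-3-yl]methyl}-5-methyl-6-(2-oxobutyl)-2H-pyran-2-one | CCC(=O)CC1=C(C)C(O)=C(CC2=C(OC)C(C)=C(CC(=O)CC)OC2=O)C(=O)O1 | intermediate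
11 | methyl (2E)-2-{[4-hydroxy-5-methyl-2-oxo-6-(2-oxobutyl)-2H-pyran-3-yl]methyl}-3-methoxy-4-methyl-5,7-dioxonon-2-enoate (racemic at C4) | CO/C(C(C)C(=O)CC(=O)CC)=C(\CC1=C(O)C(C)=C(CC(=O)CC)OC1=O)C(=O)OC | intermediate (not isolated)
12 | 3-[(2,4-dihydroxy-6-methoxy-5-methyl-3-propanoylphenyl)methyl]-4-hydroxy-5-methyl-6-(2-oxobutyl)-2H-pyran-2-one | CCC(=O)CC1=C(C)C(O)=C(Cc2c(O)c(C(=O)CC)c(O)c(C)c2OC)C(=O)O1 | intermediate (not isolated)
13 | 1-[3-{[2,4-dihydroxy-6-methoxy-5-methyl-3-propanoylphenyl]methyl}-2,4,6-trihydroxy-5-methylphenyl]propan-1-one | CCC(=O)c1c(O)c(C)c(O)c(Cc2c(O)c(C(=O)CC)c(O)c(C)c2OC)c1O | target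

**Count and risks**

Total step count: 5. Longest linear sequence: 5 steps (1 to 13).

The three steps most likely to fail:

Step 5 (double Claisen fold). The two lactones may open at unequal rates, so that the anionic hydroxy-lactone half stalls at 12. Hot methoxide may also exchange the methylene bridge between the finished rings by retro-Michael and Michael addition and so erode the unsymmetrical dimer. The fallback sets out from 6 and comes back at 13: the lactones are folded one by one before the union, and the two arenes are joined last without base. Mg(OMe)2 in MeOH should convert 6 into 1-(2,4,6-trihydroxy-3-methylphenyl)propan-1-one F1. Separately, O-methylation of 6 (Me2SO4, K2CO3, acetone) should give 4-methoxy-5-methyl-6-(2-oxobutyl)-2H-pyran-2-one F2, which Mg(OMe)2 should fold to 1-(2,6-dihydroxy-4-methoxy-3-methylphenyl)propan-1-one F3. A Mannich reaction at the only free ring carbon of F3 (CH2=NMe2+ I−, CH2Cl2) should give 1-{3-[(dimethylamino)methyl]-2,6-dihydroxy-4-methoxy-5-methylphenyl}propan-1-one F4. Heating F4 with F1 in dioxane should expel dimethylamine, and the free ring carbon of F1 should trap the quinone methide of ring B to give 13, the usual way to unsymmetrical bis(acylphloroglucinol)methanes.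

Step 4 (one O-methylation of the symmetric bis-lactone). Alkylation may fall on the lactone carbonyl oxygen (a 2-methoxy-4-pyranone unit) or take place twice. The fallback sets out from 8 and comes back at 10: the methoxy group is brought in by substitution instead of alkylation. Acid-catalysed cyclodehydration (TsOH, PhMe, 110 °C, Dean–Stark) should give the anhydro bis-lactone F5, in which one oxygen bridges C4 and C4' as a 4H-pyran ring. One equivalent of NaOMe in MeOH/THF at 0 °C should then add to C4 of one lactone and expel the C4' oxygen of the other as its stabilised anion (addition–elimination on a vinylogous ester), which on acidification is 10. The methoxy group can then sit only on a C4 oxygen and only once.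

Step 2 (lateral acylation of the lactone dianion). The sparingly soluble dianion may be quenched by proton transfer from the amide or from the product, or form incompletely. The fallback sets out from 1 and comes back at 6: the propanoyl unit is brought in masked, before the lactone is closed. Ketalisation of 1 (ethane-1,2-diol, TsOH, PhH, Dean–Stark) should give methyl (2-ethyl-1,3-dioxolan-2-yl)acetate F6. Acylation of dianion 2 (two equivalents) by the ester F6 should give methyl 6-(2-ethyl-1,3-dioxolan-2-yl)-4-methyl-3,5-dioxohexanoate F7. DBU in hot toluene should lactonise F7 to 6-[(2-ethyl-1,3-dioxolan-2-yl)methyl]-4-hydroxy-5-methyl-2H-pyran-2-one F8, and aqueous HCl in THF should unmask the ketone to give 6.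

**Further compounds**

F1 | step 5 | 1-(2,4,6-trihydroxy-3-methylphenyl)propan-1-one | CCC(=O)c1c(O)cc(O)c(C)c1O
F2 | step 5 | 4-methoxy-5-methyl-6-(2-oxobutyl)-2H-pyran-2-one | CCC(=O)CC1=C(C)C(OC)=CC(=O)O1
F3 | step 5 | 1-(2,6-dihydroxy-4-methoxy-3-methylphenyl)propan-1-one | CCC(=O)c1c(O)cc(OC)c(C)c1O
F4 | step 5 | 1-{3-[(dimethylamino)methyl]-2,6-dihydroxy-4-methoxy-5-methylphenyl}propan-1-one | CCC(=O)c1c(O)c(CN(C)C)c(OC)c(C)c1O
F5 | step 4 | anhydro bis-lactone: compound 8 with its two C4 hydroxyls replaced by one oxygen that bridges C4 and C4' (a 4H-pyran ring fused to both pyran-2-ones) | CCC(=O)CC1=C(C)C2=C(CC3=C(O2)C(C)=C(CC(=O)CC)OC3=O)C(=O)O1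
F6 | step 2 | methyl (2-ethyl-1,3-dioxolan-2-yl)acetate | CCC1(CC(=O)OC)OCCO1
F7 | step 2 | methyl 6-(2-ethyl-1,3-dioxolan-2-yl)-4-methyl-3,5-dioxohexanoate (racemic) | CCC1(CC(=O)C(C)C(=O)CC(=O)OC)OCCO1
F8 | step 2 | 6-[(2-ethyl-1,3-dioxolan-2-yl)methyl]-4-hydroxy-5-methyl-2H-pyran-2-one | CCC1(CC2=C(C)C(O)=CC(=O)O2)OCCO1
A1 | direct plan | 2,4,6-trihydroxytoluene | Cc1c(O)cc(O)cc1O
A2 | direct plan | 1-[2,6-bis(benzyloxy)-3-(bromomethyl)-4-methoxy-5-methylphenyl]propan-1-one | CCC(=O)c1c(OCc2ccccc2)c(CBr)c(OC)c(C)c1OCc1ccccc1
A3 | direct plan | 1-methoxy-2-methyl-5-{2,4-bis(benzyloxy)-6-methoxy-5-methyl-3-[1-(trimethylsilyloxy)prop-1-en-1-yl]phenyl}-1,3-bis(trimethylsilyloxy)penta-1,3-diene | COC(O[Si](C)(C)C)=C(C)C(O[Si](C)(C)C)=CCc1c(OCc2ccccc2)c(C(O[Si](C)(C)C)=CC)c(OCc2ccccc2)c(C)c1OC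
A4 | direct plan | 1-(propan-2-yloxy)pent-1-yn-3-one | CCC(=O)C#COC(C)C
A5 | direct plan | 1-[3-{[2,4-bis(benzyloxy)-6-methoxy-5-methyl-3-propanoylphenyl]methyl}-4,6-dihydroxy-5-methyl-2-(propan-2-yloxy)phenyl]propan-1-one | CCC(=O)c1c(O)c(C)c(O)c(Cc2c(OCc3ccccc3)c(C(=O)CC)c(OCc3ccccc3)c(C)c2OC)c1OC(C)C
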